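A single first-order step cannot make its product come faster while its starting material falls. Yet the north flask gains 12 percentage points of product from 10.0 min to 20.0 min, then 22 points by 30.0 min.

| flask | starting material | remark | time |
|---|---|---|---|
| north | 3 M | the very flask that is asked about, followed so far |  |
| flask | 3.0 M |  | 1.0 h |

north run (percent of the starting material charged)

| time / min | product / % | dormant form / % |
|---|---|---|
| 2.50 | 0 | 0 |
| 4.00 | 1.7 | 4.1 |
| 6.00 | 0.1 | 5.9 |
| 10.0 | 2.8 | 8.7 |
| 20.0 | 14.8 | 13.7 |
| 30.0 | 37.1 | 18.3 |

(each reading ± 1 percentage point)

1. amount of product in the flask at 1.0 h, in percent of the starting material charged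
2. amount of dormant form in the flask at 1.0 h, in percent of the starting material charged
3. amount of starting material in the flask at 1.0 h, in percent of the starting material charged



I must decide whether to read this flask at 1.0 h or leave it longer. I treat the loss of starting material to product as pseudo-first-order, with a pull of c·[product], [product] being a share of the charge. Over the last interval the balance gives a mean [starting material] of 58.0%, so from the readings:

c = ln([product] ratio) / (interval × mean) = 0.158 min⁻¹

My first round holds starting material plus product at 81.7%, and logistic growth from 30.0 min leaves:

[starting material] = 1.98%

Putting that back in, dormant form, read the same way at 0.00792 min⁻¹, gains 3.8 points. The second round gives: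

[starting material] = 2.25%, [product] = 75.6%, [dormant form] = 22.1%

The pull then halves starting material every 5.79 min. So I change nothing, read at 1.0 h, and read once more later to test that pace.

The forecast says 76% product, 21% dormant form and 3% starting material: “That looks autocatalytic”. The flask gives 79.5%, 17.4% and 3.08%.

    starting material ⇌ dormant form (K = 0.950, k = 1.50 × 10⁻⁴ s⁻¹)
    starting material + product → 2 product (k = 8.50 × 10⁻⁴ L mol⁻¹ s⁻¹)
    starting material → product (k = 2.60 × 10⁻⁵ s⁻¹)

With c as I read it from the north readings, and so with their scatter, the product of this flask at 1.0 h reckons a half-life of about 5.50 min for starting material under the pull. Yet between this flask and its neighbour left to 1.5 h, starting material goes to 1.00%, halving every 18.5 min, slower than that reckoned pace. Dormant form meanwhile falls to 13.4% in the neighbour. The flask is not at rest at 1.0 h: at 10.0 h it holds 99.8% product, 0.143% dormant form and 0.00880% starting material.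

The data come from a simulation on assumed constants.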